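## Retrosynthetic overview

1. Target ⇐ selective triacetylation of a pentaol ⇐ γ-lactone closed by an intramolecular samarium Reformatsky reaction (C8–C17) from a C7 2-bromopropanoate.
2. Key step, no macrocyclisation: the ten-membered ring comes from an anionic oxy-Cope ring expansion of a trans-decalin (C3–C8 breaks, C5–C6 forms). The C3 allenyl group becomes the 3Z-ene/5(16)-methylene diene and an (E)-2-chlorovinyl group on C8 delivers the C6 chloride.
3. Oxy-Cope substrate ⇐ C8 ketone by aldol (propynal), stannylvinyl addition, Cl-for-Sn exchange and Myers allene synthesis; ring A cis-diol by OsO4 on a ring A diene.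
4. Decalin ⇐ catalytic asymmetric Diels–Alder of 2-methoxy-5-methylbenzoquinone (ring B, bringing the oxygens of C2, C8 and C9) with (E)-piperylene (ring A).
5. Ring order: ring B (quinone) → ring A (Diels–Alder) → ten-membered ring (oxy-Cope, ring B consumed) → lactone (Reformatsky).

## Conventions and assumptions

- Briarane atom numbers (C1–C20) are used for every intermediate; ring B is C1-C2-C3-C8-C9-C10, ring A is C1-C14-C13-C12-C11-C10; β is the face of the C15 methyl on C1, α the opposite face.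
- Assumption: (R)-BINOL is taken as the ligand enantiomer that gives S at C1; if the sense is opposite, (S)-BINOL is used and nothing else changes.
- Assumption: propynal is bought (sold as a stabilised solution).
- The C4 carbinol (compounds 14, 16–19) and the CHBr carbon (25, 26) are left unassigned because both epimers converge.

## Route

Step 1
Reactants: 1 2-methoxy-5-methyl-1,4-benzoquinone; 2 (E)-penta-1,3-diene
Product: 4 trans-fused 2-methoxy-4a,8-dimethyl-4a,5,8,8a-tetrahydronaphthalene-1,4-dione (1β-CH3; 10α-H; 11α-CH3), via cis-fused endo Diels-Alder adduct 3 (not isolated)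
Conditions: TiCl2(OiPr)2 (0.2 equiv), (R)-BINOL (0.2 equiv), 4 Å MS, CH2Cl2, −30 → 0 °C; then DBU (0.1 equiv), 0 → 23 °C
Reagents that add atoms: (E)-penta-1,3-diene (2), C=C/C=C/C
Why: Diels–Alder reaction under a chelating chiral tetravalent-titanium BINOLate, which binds the C9 carbonyl and the neighbouring methoxy oxygen so that the methyl-bearing carbon C1 is the electrophilic terminus and takes the unsubstituted diene terminus C14 (ortho rule), the catalyst-shielded face fixing C1 as S; DBU then epimerises the enolisable C10 to the more stable trans-decalin, and the endo-derived C11 centre is only transient.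

Step 2
Reactants: 4 trans-fused enedione
Product: 5 12α,13β-dibromide of 4
Conditions: Br2 (1.0 equiv), CH2Cl2, −78 °C
Reagents that add atoms: bromine, BrBr
Why: Electrophilic anti addition of bromine to the only electron-rich alkene (the C3=C8 enol ether is deactivated by two carbonyls), the bromonium ion opening trans-diaxially (Fürst–Plattner) to the 12α,13β-dibromide, which masks ring A during the reduction.

Step 3
Reactants: 5 dibromo enedione
Product: 6 2β,9β-diol
Conditions: iBu2AlH (3 equiv), CH2Cl2, −78 °C; KNaC4H4O6 (aq)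
Reagents that add atoms: none
Why: 1,2-Hydride reduction of both carbonyls with hydride arriving on the α face, anti to the axial C15 methyl, which sets the equatorial 2β-alcohol and the axial 9β-alcohol (substrate control by the angular methyl).

Step 4
Reactants: 6 2β,9β-diol
Product: 7 2β,9β-bis(tert-butyldimethylsilyl) ether
Conditions: TBSOTf (2.6 equiv), 2,6-lutidine (4 equiv), CH2Cl2, −78 → −20 °C
Reagents that add atoms: tert-butyldimethylsilyl triflate, CC(C)(C)[Si](C)(C)OS(=O)(=O)C(F)(F)F
Why: Base-buffered silylation protects both secondary alcohols without touching the acid-labile enol ether and gives non-chelating ethers, as needed for Felkin–Anh control at C8 later; no stereocentre is formed.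

Step 5
Reactants: 7 bis-silyl ether dibromide
Product: 8 ring A 11,13-diene
Conditions: DBU (6 equiv), PhMe, 90 °C
Reagents that add atoms: none
Why: Twofold anti-periplanar E2 dehydrobromination (H14α/Br13β and H11β/Br12α, all axial in the rigid trans-decalin) gives the C11=C12/C13=C14 diene only after the C9 ketone is gone, so the diene cannot move into conjugation with ring B; C11 becomes sp2.

Step 6
Reactants: 8 diene methyl enol ether
Product: 9 C8 ketone
Conditions: (CO2H)2 (0.2 equiv), THF/H2O 10:1, 0 °C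
Reagents that add atoms: water, O
Why: Acid-catalysed enol ether hydrolysis (protonation at C3, hydration at C8, loss of methanol) frees the C8 ketone, the equatorial C2–OTBS bond lying in the nodal plane of the enol ether so that vinylogous ionisation (Stork–Danheiser-type transposition) is disfavoured; no stereocentre is formed.

Step 7
Reactants: 9 diene ketone
Product: 10 11α,12α-diol
Conditions: OsO4 (0.03 equiv), NMO (1.2 equiv), acetone/H2O 8:1, 0 °C
Reagents that add atoms: osmium tetroxide, O=[Os](=O)(=O)=O (catalytic oxygen carrier); N-methylmorpholine N-oxide, C[N+]1([O-])CCOCC1 (stoichiometric oxygen source)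
Why: Upjohn syn-dihydroxylation of the more electron-rich trisubstituted C11=C12 bond from the α face, away from the axial C15 methyl and the axial 9β-silyloxy group, sets 11α-OH/11β-CH3 and 12α-OH together and leaves C13=C14.

Step 8
Reactants: 10 11α,12α-diol
Product: 11 11,12-O-isopropylidene ketone
Conditions: Me2C(OMe)2 (5 equiv), PPTS (0.1 equiv), CH2Cl2, 23 °C
Reagents that add atoms: 2,2-dimethoxypropane, COC(C)(C)OC
Why: Acid-catalysed transketalisation ties the cis-diol into an acetonide, so the tertiary C11 hydroxyl cannot later form a hemiketal with the C8 ketone; no stereocentre is formed.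

Step 9
Reactants: 11 acetonide ketone; 12 propynal
Product: 14 3α-(1-hydroxyprop-2-yn-1-yl) ketone, via lithium C3=C8 enolate 13 (not isolated)
Conditions: LiN(iPr)2 (1.1 equiv), THF, −78 °C; 12 (1.3 equiv), −78 °C; AcOH, −78 °C
Reagents that add atoms: propynal (12), C#CC=O
Why: Kinetic deprotonation at the C3 methylene (the C9 hydrogen is equatorial and poorly aligned) and aldol addition on the α face of the enolate, away from the 1,3-related axial C15 methyl, place the three-carbon chain equatorial (3α); the C4 carbinol is destroyed in step 12.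

Step 10
Reactants: 14 aldol adduct; 15 (E)-1,2-bis(tributylstannyl)ethene
Product: 16 8β-hydroxy-8α-[(E)-2-(tributylstannyl)ethenyl] carbinol
Conditions: 15 (4.2 equiv), nBuLi (4.0 equiv), THF, −78 °C; CeCl3 (4.0 equiv), −78 °C; then 14, −78 → −40 °C; NH4Cl (aq)
Reagents that add atoms: (E)-1,2-bis(tributylstannyl)ethene (15), CCCC[Sn](CCCC)(CCCC)/C=C/[Sn](CCCC)(CCCC)CCCC
Why: Tin–lithium exchange gives (E)-2-(tributylstannyl)vinyllithium, whose organocerium adds 1,2 to the enolisable ketone by axial attack on the α face, antiperiplanar to the axial C9–OTBS bond (polar Felkin–Anh), so the alkenyl group is 8α and cis to the C3 chain.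

Step 11
Reactants: 16 alkenylstannane
Product: 17 8β-hydroxy-8α-[(E)-2-chloroethenyl] carbinol
Conditions: CuCl2 (2.5 equiv), THF, 0 → 23 °C
Reagents that add atoms: copper dichloride, Cl[Cu]Cl
Why: Chlorodestannylation with divalent copper chloride goes with retention of alkene geometry and turns the (E)-alkenylstannane into the (E)-2-chlorovinyl group that will carry chlorine to C6.

Step 12
Reactants: 17 propargylic alcohol
Product: 20 3α-allenyl 8α-[(E)-2-chloroethenyl] 8β-ol, via N-propargylic sulfonylhydrazide 18 (not isolated), via propargylic diazene 19 (not isolated)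
Conditions: PPh3 (1.6 equiv), DEAD (1.6 equiv), THF, −15 °C; 2-nitrobenzenesulfonylhydrazide (1.6 equiv), −15 °C; then 23 °C
Reagents that add atoms: none
Why: Myers allene synthesis, in which Mitsunobu displacement of the secondary propargylic hydroxyl (the tertiary C8 hydroxyl is inert), loss of sulfinic acid and retro-ene loss of dinitrogen from the diazene transpose the alkyne into the terminal allene C4=C5=C16 without touching C3.

Step 13
Reactants: 20 oxy-Cope substrate
Product: 23 ten-membered 6S-chloro-7-hydroxy-8-ketone (7-epi), via potassium alkoxide 21 (not isolated), via potassium enolate 22 (not isolated)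
Conditions: KN(SiMe3)2 (1.15 equiv), 18-crown-6 (1.5 equiv), THF, −78 → −20 °C; then −78 °C, (±)-2-(phenylsulfonyl)-3-phenyloxaziridine (1.5 equiv); AcOH, −78 °C
Reagents that add atoms: 2-(phenylsulfonyl)-3-phenyloxaziridine, O=S(=O)(c1ccccc1)N1OC1c1ccccc1
Why: Proposed new method: anionic oxy-Cope ring expansion of a cis-1-alkenyl-2-allenylcyclohexanol (closest known reaction types: anionic oxy-Cope expansion of cis-1,2-divinylcyclohexanols to (Z)-cyclodec-5-enones and allenyl oxy-Cope rearrangements that give 1,3-dienes), in which the chair transition state fixed by the trans-decalin (axial chlorovinyl on C8, equatorial allenyl on C3) gives the 3Z-alkene, the 5(16)-methylene and, from the (E)-chlorovinyl terminus, the 6S chloride, the C6–Cl bond lying in the nodal plane of the newly formed enolate so that E1cB loss of chloride is retarded at low temperature, and Davis hydroxylation then takes place on the only open enolate face, away from the transannular diene, giving the 7-epi alcohol that step 14 corrects.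

Step 14
Reactants: 23 7-epi α-ketol; 24 2-bromopropanoic acid (racemic)
Product: 25 7R 2-bromopropanoate
Conditions: PPh3 (2 equiv), DIAD (2 equiv), PhMe, 0 °C; then 23 and 24 (2 equiv), 0 → 23 °C
Reagents that add atoms: 2-bromopropanoic acid (24), CC(Br)C(=O)O
Why: Mitsunobu esterification, an SN2 displacement at a carbon activated by the adjacent carbonyl, inverts C7 to the natural 7R configuration and installs the Reformatsky donor in the same operation.

Step 15
Reactants: 25 7R 2-bromopropanoate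
Product: 27 protected 8S-hydroxy 17R-methyl γ-lactone, via samarium ester enolate 26 (not isolated)
Conditions: SmI2 (2.2 equiv), THF, −78 °C; NH4Cl (aq)
Reagents that add atoms: none
Why: Intramolecular samarium Reformatsky reaction in which divalent samarium reduces the α-bromo ester faster than the ketone and the tethered trivalent-samarium enolate adds to C8 from the side of the C7 oxygen and anti to the C9–OTBS bond (polar Felkin–Anh, C6–C9 backbone extended), giving the trans-fused β-hydroxy-γ-lactone (8S) with the epimerisable C17 methyl trans to the C8–C9 bond (17R).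

Step 16
Reactants: 27 protected lactone
Product: 28 2,8,9,11,12-pentaol
Conditions: HF (48% aq)/MeCN 1:10, 0 → 23 °C
Reagents that add atoms: none
Why: Acidic fluoride removes both TBS ethers and hydrolyses the acetonide without base, so the β-hydroxy lactone and the allylic chloride see no retro-aldol or elimination conditions; no stereocentre is touched.

Step 17
Reactants: 28 pentaol; 29 acetic anhydride
Product: 30 CNP0285654.2
Conditions: Ac2O (10 equiv), pyridine, 23 °C
Reagents that add atoms: acetic anhydride (29), CC(=O)OC(C)=O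
Why: Acetylation without DMAP esterifies the three secondary alcohols (C2, C9, C12) and leaves the hindered tertiary alcohols (C8, C11) free, which gives the target.

## Compound list

1 | 2-methoxy-5-methyl-1,4-benzoquinone | COC1=CC(=O)C(C)=CC1=O | starting material
2 | (E)-penta-1,3-diene | C=C/C=C/C | starting material
3 | cis-fused endo adduct, 2-methoxy-4a,8-dimethyl-4a,5,8,8a-tetrahydronaphthalene-1,4-dione (1β-CH3, 10β-H, 11α-CH3) | COC1=CC(=O)[C@@]2(C)CC=C[C@@H](C)[C@H]2C1=O | intermediate (not isolated)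
4 | trans-fused isomer of 3 (1β-CH3, 10α-H, 11α-CH3; ketones at C2 and C9, C3=C8 with OCH3 on C8, C12=C13) | COC1=CC(=O)[C@@]2(C)CC=C[C@@H](C)[C@@H]2C1=O | intermediate
5 | 12α,13β-dibromide of 4 (both bromines axial) | COC1=CC(=O)[C@@]2(C)C[C@H](Br)[C@@H](Br)[C@@H](C)[C@@H]2C1=O | intermediate
6 | 2β,9β-diol of 5 (methyl enol ether C3=C8 kept) | COC1=C[C@H](O)[C@@]2(C)C[C@H](Br)[C@@H](Br)[C@@H](C)[C@@H]2[C@@H]1O | intermediate
7 | 2β,9β-bis(tert-butyldimethylsilyl) ether of 6 | COC1=C[C@H](O[Si](C)(C)C(C)(C)C)[C@@]2(C)C[C@H](Br)[C@@H](Br)[C@@H](C)[C@@H]2[C@@H]1O[Si](C)(C)C(C)(C)C | intermediate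
8 | ring A 11,13-diene (C11=C12, C13=C14) with ring B methyl enol ether and both TBS ethers | COC1=C[C@H](O[Si](C)(C)C(C)(C)C)[C@@]2(C)C=CC=C(C)[C@@H]2[C@@H]1O[Si](C)(C)C(C)(C)C | intermediate
9 | C8 ketone (ring B: 2β-OTBS, C3H2, C8=O, 9β-OTBS; ring A 11,13-diene) | O=C1C[C@H](O[Si](C)(C)C(C)(C)C)[C@@]2(C)C=CC=C(C)[C@@H]2[C@@H]1O[Si](C)(C)C(C)(C)C | intermediate
10 | 11α,12α-diol of 9 (11β-CH3, C13=C14 kept) | O=C1C[C@H](O[Si](C)(C)C(C)(C)C)[C@@]2(C)C=C[C@@H](O)[C@@](C)(O)[C@@H]2[C@@H]1O[Si](C)(C)C(C)(C)C | intermediate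
11 | 11,12-O-isopropylidene derivative of 10 | O=C1C[C@H](O[Si](C)(C)C(C)(C)C)[C@@]2(C)C=C[C@@H](OC(C)(C)O3)[C@]3(C)[C@@H]2[C@@H]1O[Si](C)(C)C(C)(C)C | intermediate
12 | propynal | C#CC=O | starting material
13 | lithium C3=C8 enolate of 11 | [Li+].[O-]C1=C[C@H](O[Si](C)(C)C(C)(C)C)[C@@]2(C)C=C[C@@H](OC(C)(C)O3)[C@]3(C)[C@@H]2[C@@H]1O[Si](C)(C)C(C)(C)C | intermediate (not isolated)
14 | aldol adduct: 11 with a 3α-(1-hydroxyprop-2-yn-1-yl) group (C4 epimers) | O=C1[C@@H](C(O)C#C)[C@H](O[Si](C)(C)C(C)(C)C)[C@@]2(C)C=C[C@@H](OC(C)(C)O3)[C@]3(C)[C@@H]2[C@@H]1O[Si](C)(C)C(C)(C)C | intermediate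
15 | (E)-1,2-bis(tributylstannyl)ethene | CCCC[Sn](CCCC)(CCCC)/C=C/[Sn](CCCC)(CCCC)CCCC | starting material
16 | 8β-hydroxy-8α-[(E)-2-(tributylstannyl)ethenyl] carbinol from 14 | C#CC(O)[C@H]1[C@H](O[Si](C)(C)C(C)(C)C)[C@@]2(C)C=C[C@@H](OC(C)(C)O3)[C@]3(C)[C@@H]2[C@H](O[Si](C)(C)C(C)(C)C)[C@@]1(O)/C=C/[Sn](CCCC)(CCCC)CCCC | intermediate
17 | 8β-hydroxy-8α-[(E)-2-chloroethenyl] carbinol | C#CC(O)[C@H]1[C@H](O[Si](C)(C)C(C)(C)C)[C@@]2(C)C=C[C@@H](OC(C)(C)O3)[C@]3(C)[C@@H]2[C@H](O[Si](C)(C)C(C)(C)C)[C@@]1(O)/C=C/Cl | intermediate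
18 | C4 N-alkyl 2-nitrobenzenesulfonylhydrazide of 17 | C#CC(N(N)S(=O)(=O)c4ccccc4[N+](=O)[O-])[C@H]1[C@H](O[Si](C)(C)C(C)(C)C)[C@@]2(C)C=C[C@@H](OC(C)(C)O3)[C@]3(C)[C@@H]2[C@H](O[Si](C)(C)C(C)(C)C)[C@@]1(O)/C=C/Cl | intermediate (not isolated)
19 | C4 monoalkyl diazene | C#CC(N=N)[C@H]1[C@H](O[Si](C)(C)C(C)(C)C)[C@@]2(C)C=C[C@@H](OC(C)(C)O3)[C@]3(C)[C@@H]2[C@H](O[Si](C)(C)C(C)(C)C)[C@@]1(O)/C=C/Cl | intermediate (not isolated)
20 | oxy-Cope substrate: 3α-(propa-1,2-dien-1-yl)-8α-[(E)-2-chloroethenyl]-8β-ol (2β,9β-di-OTBS, 11α,12α-acetonide, 13-ene, 1β-CH3, 10α-H) | C=C=C[C@H]1[C@H](O[Si](C)(C)C(C)(C)C)[C@@]2(C)C=C[C@@H](OC(C)(C)O3)[C@]3(C)[C@@H]2[C@H](O[Si](C)(C)C(C)(C)C)[C@@]1(O)/C=C/Cl | intermediate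
21 | potassium 8-alkoxide of 20 | C=C=C[C@H]1[C@H](O[Si](C)(C)C(C)(C)C)[C@@]2(C)C=C[C@@H](OC(C)(C)O3)[C@]3(C)[C@@H]2[C@H](O[Si](C)(C)C(C)(C)C)[C@@]1([O-])/C=C/Cl.[K+] | intermediate (not isolated)
22 | ring-expanded potassium enolate (C7=C8 with C6 and C9 trans; 3Z; 5(16)-methylene; C6 chloride as in 23) | C=C1/C=C\[C@H](O[Si](C)(C)C(C)(C)C)[C@@]2(C)C=C[C@@H](OC(C)(C)O3)[C@]3(C)[C@@H]2[C@H](O[Si](C)(C)C(C)(C)C)/C([O-])=C/[C@H]1Cl.[K+] | intermediate (not isolated)
23 | ten-membered α-ketol: (3Z)-3,5(16),13-triene, 6S-chloro, 7S-hydroxy (7-epi), 8-oxo, 2,9-di-OTBS, 11,12-acetonide | C=C1/C=C\[C@H](O[Si](C)(C)C(C)(C)C)[C@@]2(C)C=C[C@@H](OC(C)(C)O3)[C@]3(C)[C@@H]2[C@H](O[Si](C)(C)C(C)(C)C)C(=O)[C@H](O)[C@H]1Cl | intermediate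
24 | 2-bromopropanoic acid (racemic) | CC(Br)C(=O)O | starting material
25 | 7R 2-bromopropanoate of the ketol (C7 inverted; CHBr epimers) | C=C1/C=C\[C@H](O[Si](C)(C)C(C)(C)C)[C@@]2(C)C=C[C@@H](OC(C)(C)O3)[C@]3(C)[C@@H]2[C@H](O[Si](C)(C)C(C)(C)C)C(=O)[C@@H](OC(=O)C(C)Br)[C@H]1Cl | intermediate
26 | diiodosamarium ester enolate of 25 | C=C1/C=C\[C@H](O[Si](C)(C)C(C)(C)C)[C@@]2(C)C=C[C@@H](OC(C)(C)O3)[C@]3(C)[C@@H]2[C@H](O[Si](C)(C)C(C)(C)C)C(=O)[C@@H](OC(O[Sm](I)I)=CC)[C@H]1Cl | intermediate (not isolated)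
27 | protected lactone: 8S-hydroxy, 17R-methyl γ-lactone (C19 carbonyl to O–C7), 6S-chloro, 2,9-di-OTBS, 11,12-acetonide | C=C1/C=C\[C@H](O[Si](C)(C)C(C)(C)C)[C@@]2(C)C=C[C@@H](OC(C)(C)O3)[C@]3(C)[C@@H]2[C@H](O[Si](C)(C)C(C)(C)C)[C@]2(O)[C@@H](C)C(=O)O[C@H]2[C@H]1Cl | intermediate
28 | (1S,2S,3Z,6S,7R,8R,9S,10S,11S,12R,17R)-6-chloro-2,8,9,11,12-pentahydroxybriara-3,5(16),13-trien-19,7-olide | C=C1/C=C\[C@H](O)[C@@]2(C)C=C[C@@H](O)[C@@](C)(O)[C@@H]2[C@H](O)[C@]2(O)[C@@H](C)C(=O)O[C@H]2[C@H]1Cl | intermediate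
29 | acetic anhydride | CC(=O)OC(C)=O | starting material
30 | CNP0285654.2, (1S,2S,3Z,6S,7R,8R,9S,10S,11S,12R,17R)-2,9,12-triacetoxy-6-chloro-8,11-dihydroxybriara-3,5(16),13-trien-19,7-olide | C=C1/C=C\[C@H](OC(C)=O)[C@@]2(C)C=C[C@@H](OC(C)=O)[C@@](C)(O)[C@@H]2[C@H](OC(C)=O)[C@]2(O)[C@@H](C)C(=O)O[C@H]2[C@H]1Cl | target

## Step count and risks

Total step count: 17. Longest linear sequence: 17 steps (from 1; 2, 12, 15, 24 and 29 are bought).

The three steps most likely to fail:

Step 13 (ring expansion and hydroxylation). The β-chloro enolate 22 may lose chloride before it is trapped, or the oxidant may come from the other face. The fallback sets out from 20 and comes back at 25. The elimination is made the plan: KN(SiMe3)2 and 18-crown-6 in THF at 0 → 23 °C take 20 through 22 to the cross-conjugated (3Z,6E)-trienone F1, the least-motion E1cB product. Weitz–Scheffer epoxidation (tBuOOH, DBU, CH2Cl2, 0 °C) on the exposed face gives the trans-6,7-epoxy ketone F2. HCl in Et2O at −40 °C opens it by SN2 at the allylic C6 with inversion to the (6S,7R)-chlorohydrin F3. F3 already has the natural C7 oxygen, so simple acylation with 2-bromopropanoyl bromide and pyridine (no inversion) gives 25.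

Step 14 (Mitsunobu inversion at a hindered α-ketol next to the CHCl carbon). Elimination may win over substitution. The fallback sets out from 20 and comes back at 25. Step 13 is run unchanged as far as enolate 22, which is quenched with N-bromosuccinimide (THF, −78 °C) instead of the oxaziridine to give the 7-bromo-6-chloro ketone F4, with bromine on the open face where 23 has its hydroxyl. CsO2CCH(Br)CH3 in DMF at 0 °C then displaces the bromide by SN2 at the α-keto carbon with inversion and gives 25 without phosphorus reagents.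

Step 15 (Reformatsky lactonisation). Divalent samarium may cleave the α-acyloxy ketone, the five-ring closure through an endocyclic enolate may be slow, or the wrong C8 face may react.

## Further compounds

F1 | step 13 | (3Z,6E)-trienone from 20 by ring expansion and loss of chloride (8-oxo, C6=C7, 5(16)-methylene, 2,9-di-OTBS, 11,12-acetonide) | O=C1/C=C/C(=C)/C=C\[C@H](O[Si](C)(C)C(C)(C)C)[C@@]2(C)C=C[C@@H](OC(C)(C)O3)[C@]3(C)[C@@H]2[C@@H]1O[Si](C)(C)C(C)(C)C
F2 | step 13 | trans-6,7-epoxy-8-ketone (C7 oxygen in the natural position) | O=C1[C@H]2O[C@@H]2C(=C)/C=C\[C@H](O[Si](C)(C)C(C)(C)C)[C@@]2(C)C=C[C@@H](OC(C)(C)O3)[C@]3(C)[C@@H]2[C@@H]1O[Si](C)(C)C(C)(C)C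
F3 | step 13 | (6S,7R)-6-chloro-7-hydroxy-8-ketone (C7 epimer of 23) | C=C1/C=C\[C@H](O[Si](C)(C)C(C)(C)C)[C@@]2(C)C=C[C@@H](OC(C)(C)O3)[C@]3(C)[C@@H]2[C@H](O[Si](C)(C)C(C)(C)C)C(=O)[C@@H](O)[C@H]1Cl
F4 | step 14 | 7-bromo-6-chloro-8-ketone (bromine in the place of the hydroxyl of 23) | C=C1/C=C\[C@H](O[Si](C)(C)C(C)(C)C)[C@@]2(C)C=C[C@@H](OC(C)(C)O3)[C@]3(C)[C@@H]2[C@H](O[Si](C)(C)C(C)(C)C)C(=O)[C@H](Br)[C@H]1Cl
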